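The time of reading is what separates elm from larch; their charges are the same.

    free monomer + initiator → living end + monomer in chains (k1 = 28.4 M⁻¹ s⁻¹)
    free monomer + living end → monomer in chains + living end, rate k2*[living end]*[free monomer] (k2 = 7110 M⁻¹ s⁻¹)
    2 initiator → spent initiator (k3 = 1370 M⁻¹ s⁻¹)

common to all: free monomer 0.50 mM; initiator 6.3 mol%

| flask | time |
|---|---|
| elm | 50 s |
| larch | 12 s |

1. which of the two ends with the longer chains by the average number of monomer units in a chain (chains begun, living or dead) ("neither" if they lie within 10%) (elm / larch / neither)
2. average number of monomer units in a chain (chains begun, living or dead) at the end, elm
3. average number of monomer units in a chain (chains begun, living or dead) at the end, larch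

- two of one species on the left: rate k times its square, two consumed each time
- the average divides the monomer in chains by the number of chains begun, living and dead together
- run time (elm): 50 s

Follow one living end. With free monomer at its charge, it adds 3.56 s⁻¹, the growth constant times that charge. Call this the pace, the pseudo-first-order rate a living end sees. While free monomer stays near its charge, a chain's length is one unit plus its age times the pace, however many chains there are.

So you need the age. At charge, initiator destroys itself at 0.0863 s⁻¹ and begins chains at 0.0142 s⁻¹, so self-loss is faster. Just 14.1% of the initiator lost at that moment begins a chain. Its first half-life by self-loss alone is 11.6 s.

My reckoning takes chains begun evenly, so their mean age is half the time of reading. For larch that gives 22.3. This should run low, because larch is read at about that half-life and chain starts thin out, which leaves the chains older than the even picture.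

Elm is read later, so its chains are older. With free monomer held, its mark is 89.9, but free monomer will fall, and I do not reckon how far. I commit to elm as the longer, below that mark.

The forecast also names elm, with 70 for elm and 24 for larch, which is above my larch figure. Its grounds: “the longer run converts far more monomer over nearly the same number of chains”.

The simulation gives elm as the longer, with 69.6 for elm and 23.8 for larch. Left ten times as long, elm reads 85.4 at 500 s and larch 84.5 at 120 s, a gap inside 10%, so read that late the answer is neither. Larch stands above the 22.3 from the pace. Stop larch at 8.0 s instead: the pace gives 15.2, and that flask reads 16.2.

The constants used here are made up; what happens was integrated by code.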